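**Assumption:** the target, 21-(furan-2-yl)henicosa-14,16-diyn-1-ol, has no stereocentre and no stereogenic double bond, so "single enantiomer" is taken to mean the one achiral compound drawn.

**Retrosynthetic overview**
1. Target = HO(CH2)13–C≡C–C≡C–(CH2)4–(2-furyl). Cut the central C15–C16 sp–sp bond to give ω-alkynol 6 (C1–C15) and alkynyl methyl sulfide 14 (C16–C21 plus furan), joined by a new palladium/copper desulfitative alkyne–alkynyl sulfide coupling.
2. Alkynol 6 comes from the alkyne zipper isomerisation of pentadec-2-yn-1-ol 4, itself from prop-2-yn-1-ol and 1-bromododecane.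
3. Sulfide 14 comes from S-methylation of 2-(hex-5-yn-1-yl)furan 12, made by acetylide displacement on 2-(4-chlorobutyl)furan 10 (2-furyllithium plus 1-bromo-4-chlorobutane).
4. Rings: the furan is bought intact and no ring is formed; there are no stereocentres to set.

**Route**

Step 1
Reactants: 1 prop-2-yn-1-ol; 2 1-bromododecane
Product: 4 pentadec-2-yn-1-ol, via dilithium salt of prop-2-yn-1-ol 3 (not isolated)
Conditions: n-BuLi (2.1 equiv), THF–DMPU, −78 to 0 °C; then 2, 0 °C to rt, 16 h; H2O
Reagents that add atoms: none
Why: Two equivalents of n-BuLi give the O,C-dilithio species, whose acetylide carbon is far more nucleophilic than the alkoxide in a dipolar cosolvent, so SN2 acetylide alkylation of the primary bromide gives the 2-alkyn-1-ol (no stereocentre formed).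

Step 2
Reactants: 4 pentadec-2-yn-1-ol
Product: 6 pentadec-14-yn-1-ol, via dipotassium salt of pentadec-14-yn-1-ol 5 (not isolated)
Conditions: KH (4 equiv), H2N(CH2)3NH2, rt, 1 h (forms KNH(CH2)3NH2); then 4, rt, 4 h; H2O
Reagents that add atoms: none
Why: Alkyne zipper reaction: reversible propargyl/allenyl proton transfers walk the triple bond along the chain, away from the alkoxide, until it is trapped as the terminal potassium acetylide, which work-up protonates (no stereocentre formed).

Step 3
Reactants: 7 furan (1.2 equiv); 8 1-bromo-4-chlorobutane
Product: 10 2-(4-chlorobutyl)furan, via 2-furyllithium 9 (not isolated)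
Conditions: n-BuLi (1.0 equiv), THF, 0 °C, 2 h; then 8, −78 °C to rt
Reagents that add atoms: none
Why: Furan is lithiated selectively at C2 (alpha-lithiation) and the aryllithium displaces bromide much faster than chloride (SN2 alkylation), keeping the chloride for the next step.

Step 4
Reactants: 10 2-(4-chlorobutyl)furan; 11 lithium acetylide–ethylenediamine complex, LiC≡CH·H2N(CH2)2NH2 (1.5 equiv)
Product: 12 2-(hex-5-yn-1-yl)furan
Conditions: NaI (10 mol %), DMSO, rt, 12 h
Reagents that add atoms: none
Why: SN2 acetylide alkylation of a primary chloride in DMSO, helped by in situ Finkelstein exchange, gives the terminal alkyne while the furan ring is inert to the reagent.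

Step 5
Reactants: 12 2-(hex-5-yn-1-yl)furan
Product: 14 2-[6-(methylsulfanyl)hex-5-yn-1-yl]furan, via lithium acetylide of 2-(hex-5-yn-1-yl)furan 13 (not isolated)
Conditions: n-BuLi (1.05 equiv), THF, −78 °C, 30 min; then MeSSMe (1.2 equiv), −78 to 0 °C; H2O
Reagents that add atoms: dimethyl disulfide, CSSC
Why: The alkyne C–H (pKa about 25) is removed long before the furan C5–H (pKa about 36), and the lithium acetylide cleaves the S–S bond of the disulfide (electrophilic sulfenylation) to give the 1-(methylthio)alkyne.

Step 6
Reactants: 14 2-[6-(methylsulfanyl)hex-5-yn-1-yl]furan (1.0 equiv); 6 pentadec-14-yn-1-ol (1.1 equiv)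
Product: 16 21-(furan-2-yl)henicosa-14,16-diyn-1-ol, via copper acetylide of pentadec-14-yn-1-ol 15 (not isolated)
Conditions: Pd2(dba)3 (2.5 mol %), P(2-furyl)3 (10 mol %), Cu(O2C-2-C4H3S) (monovalent copper thiophene-2-carboxylate, 1.5 equiv), degassed THF, 45 °C, 12 h, dark
Reagents that add atoms: none
Why: Proposed new method: a desulfitative C(sp)–C(sp) cross-coupling in which zerovalent palladium inserts into the alkynyl C–S bond of 14, the copper carboxylate deprotonates terminal alkyne 6 to copper acetylide 15 and at the same time captures the thiolate as Cu–SMe, transmetalation gives a bis(alkynyl) divalent palladium complex and reductive elimination forms the C15–C16 bond, with cross-selectivity enforced because only the sulfide can be the electrophile and no oxidant or haloalkyne is present to open Glaser or halogen-exchange homocoupling; the closest known reaction types are the Liebeskind–Srogl coupling of thioalkynes with boronic acids and the copper-mediated Sonogashira-type coupling of thioesters with terminal alkynes, and this pairing of an alkynyl sulfide with a terminal alkyne to make a 1,3-diyne is proposed here as unprecedented (no stereocentre formed; free OH and furan tolerated under the neutral, amine-free conditions).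

**Compound list**
1 | prop-2-yn-1-ol | C#CCO | starting material
2 | 1-bromododecane | CCCCCCCCCCCCBr | starting material
3 | dilithium salt of prop-2-yn-1-ol | [Li]C#CCO[Li] | intermediate
4 | pentadec-2-yn-1-ol | CCCCCCCCCCCCC#CCO | intermediate
5 | dipotassium salt of pentadec-14-yn-1-ol | [K]C#CCCCCCCCCCCCCCO[K] | intermediate
6 | pentadec-14-yn-1-ol | C#CCCCCCCCCCCCCCO | intermediate
7 | furan | c1ccoc1 | starting material
8 | 1-bromo-4-chlorobutane | ClCCCCBr | starting material
9 | 2-furyllithium | [Li]c1ccco1 | intermediate
10 | 2-(4-chlorobutyl)furan | ClCCCCc1ccco1 | intermediate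
11 | lithium acetylide–ethylenediamine complex | [Li]C#C.NCCN | starting material
12 | 2-(hex-5-yn-1-yl)furan | C#CCCCCc1ccco1 | intermediate
13 | lithium acetylide of 2-(hex-5-yn-1-yl)furan | [Li]C#CCCCCc1ccco1 | intermediate
14 | 2-[6-(methylsulfanyl)hex-5-yn-1-yl]furan | CSC#CCCCCc1ccco1 | intermediate
15 | copper acetylide of pentadec-14-yn-1-ol | [Cu]C#CCCCCCCCCCCCCCO | intermediate
16 | 21-(furan-2-yl)henicosa-14,16-diyn-1-ol | OCCCCCCCCCCCCCC#CC#CCCCCc1ccco1 | target

**Summary**
Total step count: 6.
Longest linear sequence: 4 steps (7 → 10 → 12 → 14 → 16); the other branch is 3 steps (1 + 2 → 4 → 6 → 16).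

**Steps most likely to fail**

Step 6 (the proposed new coupling) is the riskiest. The alkynyl–palladium–thiolate pair may add across alkyne 6 (alkynylthiolation) instead of being intercepted by the copper acetylide. Oxidative addition into an alkyl-substituted thioalkyne may be slow. The diyne product may also be consumed by palladium hydride chemistry. The fallback is known chemistry, a Cadiot–Chodkiewicz coupling; it sets out from 6 and from 12 (the precursor of 14) and comes back to the route at 16. Alkynol 6 is brominated at the alkyne terminus (N-bromosuccinimide, AgNO3 10 mol %, acetone, rt) to give 15-bromopentadec-14-yn-1-ol F1. F1 is then coupled with terminal alkyne 12 (CuCl 5 mol %, NH2OH·HCl, 30% aqueous n-BuNH2, Et2O/MeOH, 0 °C) to give 16 directly. The bromine is placed on the alkynol and not on the furan partner because N-bromosuccinimide would also attack the furan ring.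

Step 2 (zipper over twelve positions) can stall or give internal alkyne mixtures if the amide base is wet or partly spent. The fallback replaces the isomerisation by a C–C bond formation; it sets out from 11 and comes back at 6. Commercial tridecane-1,13-diol is monobrominated (48% aqueous HBr, toluene, reflux) to 13-bromotridecan-1-ol F2. F2 is alkylated with 11 (2.5 equiv, DMSO, rt; one equivalent is consumed by the hydroxyl group) to give 6.

Step 1 (dianion alkylation with a long, poorly soluble bromide) can suffer from low conversion or O-alkylation. The fallback forms the C1–C2 bond instead of the C3–C4 bond; it sets out from 2 and 11 and comes back at 4. Bromide 2 is alkylated with 11 (DMSO, rt) to tetradec-1-yne F3. F3 is deprotonated (n-BuLi, THF, −78 °C) and hydroxymethylated with paraformaldehyde (−78 °C to rt, then H2O) to give 4.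

**Further compounds**
F1 | step 6 | 15-bromopentadec-14-yn-1-ol | BrC#CCCCCCCCCCCCCCO
F2 | step 2 | 13-bromotridecan-1-ol | OCCCCCCCCCCCCCBr
F3 | step 1 | tetradec-1-yne | C#CCCCCCCCCCCCC
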